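**Retrosynthetic overview**
1. The target is two (2S)-7-hydroxy-5-methoxyflavan halves joined C8(unit A)–CH2–C6(unit B); both halves are cut back to one chromanol, (2S)-7-benzyloxy-5-methoxyflavan-8-ol 10.
2. The C8 oxygen of 10 is used twice: as its triflate it is exchanged for the bridging carbon of unit A (12), and in unit B it blocks C8 so that Friedel–Crafts benzylation by 12 can only occur at C6; it is then removed by reduction of the triflate.
3. The pyran ring of each half is not closed directly: phenol 8 is dearomatised at its chain-bearing carbon to a five-membered oxaspiro ring (9), which expands to the six-membered pyran by 1,2-shift of the ring CH2 (dienone-phenol type).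
4. Enabling feature: in the benzo ring of unit A the oxygen at C8 is ortho to C8a, and the carbon that becomes C4a is an unsubstituted CH in 8; the C8–OH/C8a pair allows spirocyclisation at C8a, and the adjacent CH accepts the migrating C4.
5. The C2 stereocentre is set by asymmetric transfer hydrogenation of ketone 7 (from aldol condensation of 4 with acetophenone). Ring order: both benzene rings come from 1, then the transient spiro oxolane, then the pyran, then union of the halves.

Key step: step 6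

Remark: 2-(benzyloxy)-4-methoxybenzaldehyde 1 and acetophenone 5 are taken as catalogue compounds; both stereocentres of the target are (S), and each is the untouched carbinol carbon of alcohol 8.

**Step 1**
Reactants: 1 2-(benzyloxy)-4-methoxybenzaldehyde
Product: 3 2-(benzyloxy)-4-methoxyphenol, via aryl formate 2 (not isolated)
Conditions: mCPBA, CH2Cl2, 0 °C to rt; then K2CO3 (cat.), MeOH, rt
Reagents that add atoms: mCPBA (3-chloroperoxybenzoic acid) O=C(OO)c1cccc(Cl)c1
Why: Dakin-type oxidation, in which Baeyer–Villiger insertion into the electron-rich benzaldehyde (aryl migration) should give formate 2, cleaved by methanolysis to the phenol; no stereocentre.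

**Step 2**
Reactants: 3 2-(benzyloxy)-4-methoxyphenol
Product: 4 3-(benzyloxy)-2-hydroxy-5-methoxybenzaldehyde
Conditions: MgCl2, Et3N, (CH2O)n, MeCN, reflux
Reagents that add atoms: formaldehyde (as paraformaldehyde) C=O
Why: Casnati–Skattebøl ortho-formylation, in which the magnesium phenoxide delivers formaldehyde to the only free ortho position and a second formaldehyde oxidises the benzylic alkoxide; no stereocentre.

**Step 3**
Reactants: 4 3-(benzyloxy)-2-hydroxy-5-methoxybenzaldehyde, 5 acetophenone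
Product: 6 (E)-3-[3-(benzyloxy)-2-hydroxy-5-methoxyphenyl]-1-phenylprop-2-en-1-one
Conditions: KOH, EtOH/H2O, rt, N2; then dilute HCl
Reagents that add atoms: none
Why: Claisen–Schmidt aldol condensation of the enolate of 5 with the non-enolisable aldehyde 4 should give the thermodynamically favoured (E)-enone; no stereocentre.

**Step 4**
Reactants: 6 (E)-3-[3-(benzyloxy)-2-hydroxy-5-methoxyphenyl]-1-phenylprop-2-en-1-one
Product: 7 3-[3-(benzyloxy)-2-hydroxy-5-methoxyphenyl]-1-phenylpropan-1-one
Conditions: H2 (1 atm), Pd/C, Ph2S (cat.), EtOAc, rt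
Reagents that add atoms: none
Why: Catalytic hydrogenation of the conjugated C=C over diphenyl sulfide-poisoned Pd/C, a catalyst type that spares aryl benzyl ethers and aryl ketones; no stereocentre.

**Step 5**
Reactants: 7 3-[3-(benzyloxy)-2-hydroxy-5-methoxyphenyl]-1-phenylpropan-1-one
Product: 8 (S)-2-(benzyloxy)-6-(3-hydroxy-3-phenylpropyl)-4-methoxyphenol
Conditions: RuCl(p-cymene)[(S,S)-TsDPEN] (1 mol %), HCO2H/Et3N (5:2), rt
Reagents that add atoms: none
Why: Noyori asymmetric transfer hydrogenation of an aryl alkyl ketone, in which the (S,S)-TsDPEN ligand controls the face of hydride delivery and should give the (S)-carbinol as it does for acetophenone.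

**Step 6**
Reactants: 8 (S)-2-(benzyloxy)-6-(3-hydroxy-3-phenylpropyl)-4-methoxyphenol
Product: 10 (2S)-7-(benzyloxy)-5-methoxy-2-phenyl-3,4-dihydro-2H-chromen-8-ol, via ortho-quinol spiroether 9 (not isolated)
Conditions: PhI(OAc)2 (1.0 equiv), CH2Cl2/HFIP (4:1), −40 °C; then BF3·OEt2 (0.3 equiv), −40 to 0 °C
Reagents that add atoms: none
Why: Proposed new method: PhI(OAc)2 should turn phenol 8 into an aryloxy iodane (trivalent iodine) whose side-chain hydroxyl attacks the chain-bearing ortho carbon with loss of PhI to give ortho-quinol spiroether 9, and BF3 then complexes the dienone carbonyl so that the ring CH2 shifts from the spiro carbon to the neighbouring cationic CH, leaving an aryloxocarbenium ion that loses a proton to give aromatic 10. The closest known reaction type is oxidative spiroetherification of 4-(3-hydroxyalkyl)phenols followed by acid-mediated dienone-phenol ring expansion of the 1-oxaspiro[4.5]deca-6,9-dien-8-ones to chroman-6-ols, together with the dienone-phenol rearrangement of 6,6-disubstituted cyclohexa-2,4-dienones; the ortho-quinol spiroether case is the new element. The oxolane closes by 5-exo attack of oxygen on the dearomatised ring, and the pyran arises from it by 1,2-shift of carbon, five-membered to six-membered. No stereocentre is created: C2 is the carbinol carbon of 8 and none of its bonds is touched, so (S) is carried over with retention, and both spiro epimers of 9 converge because the spiro carbon becomes sp2. The step needs ortho rather than para attack in the dearomatisation, secured by intramolecular delivery in weakly nucleophilic HFIP while the para carbon carries OMe and has no partner, and it needs carbon rather than oxygen migration to a single terminus, secured because only the carbon shift leaves an oxygen-stabilised cation and the other neighbour of the spiro carbon is the carbonyl carbon.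

**Step 7**
Reactants: 10 (2S)-7-(benzyloxy)-5-methoxy-2-phenyl-3,4-dihydro-2H-chromen-8-ol
Product: 11 (2S)-7-(benzyloxy)-5-methoxy-2-phenyl-3,4-dihydro-2H-chromen-8-yl trifluoromethanesulfonate
Conditions: Tf2O, pyridine, CH2Cl2, 0 °C
Reagents that add atoms: triflic anhydride O=S(=O)(OS(=O)(=O)C(F)(F)F)C(F)(F)F
Why: O-Sulfonylation of the phenol with triflic anhydride and pyridine; no stereocentre is touched.

**Step 8**
Reactants: 11 (2S)-7-(benzyloxy)-5-methoxy-2-phenyl-3,4-dihydro-2H-chromen-8-yl trifluoromethanesulfonate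
Product: 12 [(2S)-7-(benzyloxy)-5-methoxy-2-phenyl-3,4-dihydro-2H-chromen-8-yl]methanol
Conditions: potassium (acetoxymethyl)trifluoroborate, Pd(dba)2 (5 mol %), RuPhos (10 mol %), Na2CO3, dioxane/H2O (10:1), 100 °C
Reagents that add atoms: potassium (acetoxymethyl)trifluoroborate CC(=O)OC[B-](F)(F)F.[K+]
Why: Suzuki–Miyaura hydroxymethylation of an aryl triflate with an acetoxymethyltrifluoroborate (acetate hydrolysed in situ), the bulky RuPhos ligand allowing oxidative addition at the di-ortho-oxygenated carbon; no stereocentre is touched.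

**Step 9**
Reactants: 12 [(2S)-7-(benzyloxy)-5-methoxy-2-phenyl-3,4-dihydro-2H-chromen-8-yl]methanol, 10 (2S)-7-(benzyloxy)-5-methoxy-2-phenyl-3,4-dihydro-2H-chromen-8-ol
Product: 13 (2S)-7-(benzyloxy)-6-{[(2S)-7-(benzyloxy)-5-methoxy-2-phenyl-3,4-dihydro-2H-chromen-8-yl]methyl}-5-methoxy-2-phenyl-3,4-dihydro-2H-chromen-8-ol
Conditions: 10 (3 equiv, excess recovered), TFA (0.2 equiv), CH2Cl2, 0 °C, slow addition of 12
Reagents that add atoms: none
Why: Acid-catalysed Friedel–Crafts benzylation, in which the 2,4,6-trioxygenated benzyl cation from 12 should attack C6 of 10, the only unsubstituted ring position of the nucleophile, which is kept in excess to outrun self-condensation of 12; no stereocentre is touched.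

**Step 10**
Reactants: 13 (2S)-7-(benzyloxy)-6-{[(2S)-7-(benzyloxy)-5-methoxy-2-phenyl-3,4-dihydro-2H-chromen-8-yl]methyl}-5-methoxy-2-phenyl-3,4-dihydro-2H-chromen-8-ol
Product: 14 (2S)-7-(benzyloxy)-6-{[(2S)-7-(benzyloxy)-5-methoxy-2-phenyl-3,4-dihydro-2H-chromen-8-yl]methyl}-5-methoxy-2-phenyl-3,4-dihydro-2H-chromen-8-yl trifluoromethanesulfonate
Conditions: Tf2O, pyridine, CH2Cl2, 0 °C
Reagents that add atoms: triflic anhydride O=S(=O)(OS(=O)(=O)C(F)(F)F)C(F)(F)F
Why: O-Sulfonylation of the single free phenol with triflic anhydride and pyridine; no stereocentre is touched.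

**Step 11**
Reactants: 14 (2S)-7-(benzyloxy)-6-{[(2S)-7-(benzyloxy)-5-methoxy-2-phenyl-3,4-dihydro-2H-chromen-8-yl]methyl}-5-methoxy-2-phenyl-3,4-dihydro-2H-chromen-8-yl trifluoromethanesulfonate
Product: 15 (2S)-7-(benzyloxy)-6-{[(2S)-7-(benzyloxy)-5-methoxy-2-phenyl-3,4-dihydro-2H-chromen-8-yl]methyl}-5-methoxy-2-phenyl-3,4-dihydro-2H-chromene
Conditions: Pd(OAc)2 (5 mol %), dppf (10 mol %), HCO2H, Et3N, DMF, 80 °C
Reagents that add atoms: none
Why: Palladium-catalysed formate reduction of an aryl triflate (oxidative addition, formate-to-hydride exchange, reductive elimination), conditions to which benzyl ethers and the benzylic C2–O bonds are stable; no stereocentre is touched.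

**Step 12**
Reactants: 15 (2S)-7-(benzyloxy)-6-{[(2S)-7-(benzyloxy)-5-methoxy-2-phenyl-3,4-dihydro-2H-chromen-8-yl]methyl}-5-methoxy-2-phenyl-3,4-dihydro-2H-chromene
Product: 16 (2S)-6-{[(2S)-7-hydroxy-5-methoxy-2-phenyl-3,4-dihydro-2H-chromen-8-yl]methyl}-5-methoxy-2-phenyl-3,4-dihydro-2H-chromen-7-ol (CNP0178097.1)
Conditions: H2 (1 atm), Pd/C, EtOAc/MeOH, rt
Reagents that add atoms: none
Why: Hydrogenolysis of the two aryl benzyl ethers over Pd/C under neutral conditions, which should leave the flavan C2–O bonds and both (S) centres intact.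

**Compound list**
1 | 2-(benzyloxy)-4-methoxybenzaldehyde | O=Cc1ccc(OC)cc1OCc1ccccc1 | starting material
2 | 2-(benzyloxy)-4-methoxyphenyl formate | O=COc1ccc(OC)cc1OCc1ccccc1 | intermediate (not isolated)
3 | 2-(benzyloxy)-4-methoxyphenol | Oc1ccc(OC)cc1OCc1ccccc1 | intermediate
4 | 3-(benzyloxy)-2-hydroxy-5-methoxybenzaldehyde | O=Cc1cc(OC)cc(OCc2ccccc2)c1O | intermediate
5 | acetophenone | CC(=O)c1ccccc1 | starting material
6 | (E)-3-[3-(benzyloxy)-2-hydroxy-5-methoxyphenyl]-1-phenylprop-2-en-1-one | O=C(/C=C/c1cc(OC)cc(OCc2ccccc2)c1O)c1ccccc1 | intermediate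
7 | 3-[3-(benzyloxy)-2-hydroxy-5-methoxyphenyl]-1-phenylpropan-1-one | O=C(CCc1cc(OC)cc(OCc2ccccc2)c1O)c1ccccc1 | intermediate
8 | (S)-2-(benzyloxy)-6-(3-hydroxy-3-phenylpropyl)-4-methoxyphenol | O[C@@H](CCc1cc(OC)cc(OCc2ccccc2)c1O)c1ccccc1 | intermediate
9 | (2S)-7-(benzyloxy)-9-methoxy-2-phenyl-1-oxaspiro[4.5]deca-7,9-dien-6-one (both epimers at the spiro carbon) | O=C1C(OCc2ccccc2)=CC(OC)=CC12CC[C@@H](c3ccccc3)O2 | intermediate (not isolated)
10 | (2S)-7-(benzyloxy)-5-methoxy-2-phenyl-3,4-dihydro-2H-chromen-8-ol | COc1cc(OCc2ccccc2)c(O)c2c1CC[C@@H](c1ccccc1)O2 | intermediate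
11 | (2S)-7-(benzyloxy)-5-methoxy-2-phenyl-3,4-dihydro-2H-chromen-8-yl trifluoromethanesulfonate | COc1cc(OCc2ccccc2)c(OS(=O)(=O)C(F)(F)F)c2c1CC[C@@H](c1ccccc1)O2 | intermediate
12 | [(2S)-7-(benzyloxy)-5-methoxy-2-phenyl-3,4-dihydro-2H-chromen-8-yl]methanol | COc1cc(OCc2ccccc2)c(CO)c2c1CC[C@@H](c1ccccc1)O2 | intermediate
13 | (2S)-7-(benzyloxy)-6-{[(2S)-7-(benzyloxy)-5-methoxy-2-phenyl-3,4-dihydro-2H-chromen-8-yl]methyl}-5-methoxy-2-phenyl-3,4-dihydro-2H-chromen-8-ol | COc1c(Cc3c(OCc4ccccc4)cc(OC)c4CC[C@@H](c5ccccc5)Oc34)c(OCc2ccccc2)c(O)c2c1CC[C@@H](c1ccccc1)O2 | intermediate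
14 | (2S)-7-(benzyloxy)-6-{[(2S)-7-(benzyloxy)-5-methoxy-2-phenyl-3,4-dihydro-2H-chromen-8-yl]methyl}-5-methoxy-2-phenyl-3,4-dihydro-2H-chromen-8-yl trifluoromethanesulfonate | COc1c(Cc3c(OCc4ccccc4)cc(OC)c4CC[C@@H](c5ccccc5)Oc34)c(OCc2ccccc2)c(OS(=O)(=O)C(F)(F)F)c2c1CC[C@@H](c1ccccc1)O2 | intermediate
15 | (2S)-7-(benzyloxy)-6-{[(2S)-7-(benzyloxy)-5-methoxy-2-phenyl-3,4-dihydro-2H-chromen-8-yl]methyl}-5-methoxy-2-phenyl-3,4-dihydro-2H-chromene | COc1c(Cc3c(OCc4ccccc4)cc(OC)c4CC[C@@H](c5ccccc5)Oc34)c(OCc2ccccc2)cc2c1CC[C@@H](c1ccccc1)O2 | intermediate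
16 | (2S)-6-{[(2S)-7-hydroxy-5-methoxy-2-phenyl-3,4-dihydro-2H-chromen-8-yl]methyl}-5-methoxy-2-phenyl-3,4-dihydro-2H-chromen-7-ol | COc1cc(O)c(Cc2c(O)cc3c(c2OC)CC[C@@H](c2ccccc2)O3)c2c1CC[C@@H](c1ccccc1)O2 | target

Total step count: 12
Longest linear sequence: 12 (steps 1 to 12; chromanol 10 enters twice, directly in step 9 and through steps 7 and 8)

**Steps most likely to fail**

Step 6. The dearomatisation may be diverted to the methoxy-bearing para carbon (oxidative loss of that position as a quinone), or spiroether 9 may dimerise by cycloaddition faster than the carbon shift occurs. The fallback uses only known reactions, closes the pyran without ring expansion and oxygenates C8 afterwards; it sets out from acetophenone 5 and comes back at 10. Acetophenone 5 is condensed (KOH, EtOH) with 4-(benzyloxy)-2-hydroxy-6-methoxybenzaldehyde to (E)-3-[4-(benzyloxy)-2-hydroxy-6-methoxyphenyl]-1-phenylprop-2-en-1-one F1, which is hydrogenated (H2, Pd/C, Ph2S) to 3-[4-(benzyloxy)-2-hydroxy-6-methoxyphenyl]-1-phenylpropan-1-one F2. Transfer hydrogenation with RuCl(p-cymene)[(R,R)-TsDPEN] in HCO2H/Et3N should give (R)-5-(benzyloxy)-2-(3-hydroxy-3-phenylpropyl)-3-methoxyphenol F3, and Mitsunobu cyclisation (PPh3, DIAD, THF, inversion) then gives (2S)-7-(benzyloxy)-5-methoxy-2-phenyl-3,4-dihydro-2H-chromene F4. Bromination with NBS (CH2Cl2, −78 °C), expected by analogy with other 5,7-dialkoxyflavans to prefer C8, gives (2S)-7-(benzyloxy)-8-bromo-5-methoxy-2-phenyl-3,4-dihydro-2H-chromene F5, and palladium-catalysed hydroxylation (KOH, Pd2(dba)3, tBuXPhos, dioxane/H2O, 100 °C) returns 10.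

Step 9. The benzylic cation from 12 may be captured by the free C6 position of a second molecule of 12 or of product 13, so that oligomers grow at the expense of the cross-coupled product. The fallback blocks that position with a group that the later triflate reduction removes; it sets out from 12 and comes back at 15. NBS (MeCN, −20 °C) brominates the only ring CH of 12 to give [(2S)-7-(benzyloxy)-6-bromo-5-methoxy-2-phenyl-3,4-dihydro-2H-chromen-8-yl]methanol F6. Benzylation of 10 with F6 (TFA cat., CH2Cl2, 0 °C) gives (2S)-7-(benzyloxy)-6-{[(2S)-7-(benzyloxy)-6-bromo-5-methoxy-2-phenyl-3,4-dihydro-2H-chromen-8-yl]methyl}-5-methoxy-2-phenyl-3,4-dihydro-2H-chromen-8-ol F7. Triflation (Tf2O, pyridine) gives (2S)-7-(benzyloxy)-6-{[(2S)-7-(benzyloxy)-6-bromo-5-methoxy-2-phenyl-3,4-dihydro-2H-chromen-8-yl]methyl}-5-methoxy-2-phenyl-3,4-dihydro-2H-chromen-8-yl trifluoromethanesulfonate F8, and the formate reduction of step 11 (Pd(OAc)2, dppf, HCO2H, Et3N) then cleaves both the C–OTf and the C–Br bond to give 15.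

Step 8. Transmetalation of the sp3 trifluoroborate at the crowded arylpalladium centre may be slow, so that protodeboronation of the reagent and hydrolysis of the triflate back to phenol 10 take over. The fallback brings in the carbon as CO, whose insertion is little affected by crowding; it sets out from 11 and comes back at 12. Methoxycarbonylation (CO 1 atm, MeOH, Pd(OAc)2, dppp, Et3N, DMSO, 70 °C) gives methyl (2S)-7-(benzyloxy)-5-methoxy-2-phenyl-3,4-dihydro-2H-chromene-8-carboxylate F9, which LiAlH4 (THF, 0 °C) reduces to 12.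

**Further compounds**
F1 | step 6 | (E)-3-[4-(benzyloxy)-2-hydroxy-6-methoxyphenyl]-1-phenylprop-2-en-1-one | O=C(/C=C/c1c(O)cc(OCc2ccccc2)cc1OC)c1ccccc1
F2 | step 6 | 3-[4-(benzyloxy)-2-hydroxy-6-methoxyphenyl]-1-phenylpropan-1-one | O=C(CCc1c(O)cc(OCc2ccccc2)cc1OC)c1ccccc1
F3 | step 6 | (R)-5-(benzyloxy)-2-(3-hydroxy-3-phenylpropyl)-3-methoxyphenol | O[C@H](CCc1c(O)cc(OCc2ccccc2)cc1OC)c1ccccc1
F4 | step 6 | (2S)-7-(benzyloxy)-5-methoxy-2-phenyl-3,4-dihydro-2H-chromene | COc1cc(OCc2ccccc2)cc2c1CC[C@@H](c1ccccc1)O2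
F5 | step 6 | (2S)-7-(benzyloxy)-8-bromo-5-methoxy-2-phenyl-3,4-dihydro-2H-chromene | COc1cc(OCc2ccccc2)c(Br)c2c1CC[C@@H](c1ccccc1)O2
F6 | step 9 | [(2S)-7-(benzyloxy)-6-bromo-5-methoxy-2-phenyl-3,4-dihydro-2H-chromen-8-yl]methanol | COc1c(Br)c(OCc2ccccc2)c(CO)c2c1CC[C@@H](c1ccccc1)O2
F7 | step 9 | (2S)-7-(benzyloxy)-6-{[(2S)-7-(benzyloxy)-6-bromo-5-methoxy-2-phenyl-3,4-dihydro-2H-chromen-8-yl]methyl}-5-methoxy-2-phenyl-3,4-dihydro-2H-chromen-8-ol | COc1c(Cc3c(OCc4ccccc4)c(Br)c(OC)c4CC[C@@H](c5ccccc5)Oc34)c(OCc2ccccc2)c(O)c2c1CC[C@@H](c1ccccc1)O2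
F8 | step 9 | (2S)-7-(benzyloxy)-6-{[(2S)-7-(benzyloxy)-6-bromo-5-methoxy-2-phenyl-3,4-dihydro-2H-chromen-8-yl]methyl}-5-methoxy-2-phenyl-3,4-dihydro-2H-chromen-8-yl trifluoromethanesulfonate | COc1c(Cc3c(OCc4ccccc4)c(Br)c(OC)c4CC[C@@H](c5ccccc5)Oc34)c(OCc2ccccc2)c(OS(=O)(=O)C(F)(F)F)c2c1CC[C@@H](c1ccccc1)O2
F9 | step 8 | methyl (2S)-7-(benzyloxy)-5-methoxy-2-phenyl-3,4-dihydro-2H-chromene-8-carboxylate | COc1cc(OCc2ccccc2)c(C(=O)OC)c2c1CC[C@@H](c1ccccc1)O2
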